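## Structural features

The target 17 is a biflavanone made of two 2-aryl-chroman-4-one units. Unit 1 is a 5,7-dihydroxyflavanone whose ring B is a para-phenylene. Its 4'-oxygen is bonded to C6'' of ring A of unit 2, a 5'',7''-dihydroxyflavanone that carries a 4-hydroxyphenyl group at C2''. The link is therefore a diaryl ether whose oxygen sits between two oxygenated carbons (C5'' and C7'') on an electron-rich ring. The two stereocentres, C2 and C2'', are both S; they are not adjacent but are separated by ring B of unit 1 and the ether oxygen, so neither can steer the other. Each is a benzylic ether carbon β to a ketone: base can open the pyranone by retro-oxa-Michael reaction and erase the configuration, the C2–O bonds can be hydrogenolysed, and the five phenols (above all the 5,6,7-trioxygenated ring A of unit 2) are easily oxidised. The real difficulty is threefold: two remote, labile centres of the same sense; the choice of which ortho oxygen of ring A of unit 2 becomes O1'' (6-aryloxy versus 8-aryloxy flavanone); and the flanked ether. The key step exploits that both heterocycles end in the same bond, O1–C2 and O1''–C2'', each β to its C4 carbonyl and of the same configuration, so one chiral catalyst can run the same conjugate addition at both ends of a bis-enone.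

## Logic of the disconnections

17 ⇒ 16. The five phenolic O–H groups are traced back to O–CH2Ph bonds. Free phenols would not survive enolate chemistry, amine-catalysed condensation or the persulfate step, and benzyl ethers leave under neutral conditions that do not open the pyranone rings. The gain is an oxidation-stable, non-acidic intermediate. The demand is a hydrogenolysis that spares the benzylic C2–O1 and C2''–O1'' bonds and both ketones.

16 ⇒ 14 (through 15). In the reverse sense a carboxyl carbon is added at C3 and at C3'' (the C3–CO2tBu and C3''–CO2tBu bonds). The ester turns each enone into a two-point-binding, more electrophilic alkylidene β-dicarbonyl unit, which is what makes the ring closure catalysable; tert-butyl is chosen because it leaves with acid, not base. Nothing is gained in size, but an uncontrolled chalcone-to-flavanone closure becomes a controlled one. The demand is dealkylation and decarboxylation in warm acid without ring opening.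

14 ⇒ 13. The O1–C2 and O1''–C2'' bonds are cut. Both pyranone rings and both stereocentres disappear, leaving an achiral open-chain bis-enone. The forward step must control the enone face twice and must use the correct phenol on each ring A.

13 ⇒ 12 + 9. The C=C bond of the arm of unit 1 (benzylic carbon to α-carbon of the keto ester) is cut. This removes the whole of ring A of unit 1 as a simple β-keto ester. The forward condensation has to be mild enough to leave the alkylidene unit and the free phenol of 12 alone.

12 ⇒ 11 ⇒ 8 + 10. The aldehyde of 12 is first returned to its dioxolane, then the C=C bond of the arm of unit 2 is cut. The masking is needed because the diaryl ether core carries both a nucleophilic β-keto ester and an electrophilic aldehyde and would otherwise condense with itself. The gain is that ring B of unit 2 arrives as 10. The demand is an unmasking by weak acid that leaves the tert-butyl ester and the enone intact.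

8 ⇒ 7 and 9 ⇒ 2. In each case the bond between the methyl carbon of the aryl methyl ketone and the ester carbonyl carbon is cut. Both β-keto esters then come from acetophenones by one and the same operation. The demand is C-acylation in the presence of a free ortho-phenol, and for 7 an aldehyde that is already masked, since an enolate and a free aldehyde cannot coexist.

7 ⇒ 6 ⇒ 4 + 5. After removal of the dioxolane, the ether bond between the oxygen on C6'' and C4' of ring B of unit 1 is cut. C4' is para to a formyl group and therefore open to addition–elimination, whereas ring A of unit 2 is far too electron-rich to serve as the electrophile. Ring B of unit 1 with its carbon substituent is thereby reduced to 5. The demand is reaction at the flanked phenol and not at the chelated one, and no aldol reaction between the methyl ketone and the aldehyde.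

4 ⇒ 2 ⇒ 1. The C–O bond at the future C6'' is cut, then two O–benzyl bonds. Compound 2 already has the ring A pattern needed in both units (free phenol ortho to the acetyl group, benzyl on the other ortho oxygen), and hydroxylation para to its free phenol places the extra oxygen exactly between the two benzyloxy groups. One intermediate thus serves both halves. The demands are para-selective hydroxylation and a dibenzylation that leaves the chelated hydroxyl free.

## Other disconnections considered

Alternative 1: The cut is the C4a''–C5'' bond, so that ring A of unit 2 is built last on a preformed chiral dihydropyranone. In the forward step a base converts the open-chain keto ester A1 into its extended enolate; the ring carbon that becomes C4a'' attacks the methyl ester carbon that becomes C5'', and double enolisation aromatises the new ring to the bromo flavanone A2.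
- In its favour: the 5,6,7-oxygen pattern with the 6-aryloxy group is assembled unambiguously, and O1'' is already in the ring, so no question arises as to which ortho oxygen closes. On this point it is better than the chosen plan, which depends on the para-selectivity of step 2 and on a blocking benzyl group. The C2'' centre could come from a catalytic asymmetric hetero-Diels–Alder reaction, which is the equal of the chosen plan for that one centre. Aromatisation is also a stronger driving force than a reversible conjugate addition.
- Against it here: C2'' in A1 lies β to a ketone with the ring oxygen as leaving group, so the base needed for the condensation can open the ring by E1cB elimination and erode the configuration. A2 still lacks the whole of unit 1: the bromide must become a formyl group in the presence of a ketone and two free phenols, and C2 then needs a second, separate asymmetric ring closure.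
- Comparison: the alternative is stronger on regiochemistry of ring A of unit 2. The chosen plan is stronger on convergence, because it sets both centres in one operation and never exposes a finished stereocentre to strong base. The step count of the alternative would be clearly higher.

Alternative 2: The cut removes the C2'–C3' and C4'–C5' bonds, so that ring B of unit 1 is made instead of bought. In the forward step the aryl ethynyl ether A3 adds across C3 and C6 of methyl coumalate A4 in an inverse-demand Diels–Alder reaction; the bridged lactone loses carbon dioxide and gives the diaryl ether ester A5 with the aryloxy group para to the ester.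
- In its favour: the regiochemistry follows from the polarisation of both partners. The reaction is thermal and neutral, and no aryl electrophile has to be brought to a flanked phenol oxygen. The protected oxygen para to the ether could later direct ortho-metalation for the acyl carbon. It is better than steps 2 and 3 of the chosen plan in that it has no competition between two phenols, no methyl ketone next to an aldehyde under base and no persulfate oxidation.
- Against it here: A3 needs its own multi-step preparation and is sensitive. A5 is at the ester oxidation level and its ring A still has no acyl carbon. The step makes neither a stereocentre nor a pyranone ring.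
- Comparison: this is a different way to the diaryl ether core, not a rival of the ring-closing step; it would have to be followed by the same twofold closure or an equivalent. In step economy it is inferior, since ring B of unit 1 is available intact as 5 and the ether is made in one step.

Alternative 3: The cut is at O1–C8a and O1''–C8a''. In the forward step CuI with a phenanthroline ligand and Cs2CO3 (or Pd(OAc)2 with a bulky biarylphosphine) joins each (S)-carbinol oxygen of the dibromo diol A6 to its ortho-bromoarene carbon and gives the bis-flavan A7; the C4 and C4'' carbonyls are introduced afterwards.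
- In its favour: the two carbinol centres would come from catalytic asymmetric ketone reduction and are configurationally robust. The coupling does not touch them and no retro-Michael pathway exists at the flavan stage. On stereochemical security it is better than the chosen plan, and it equals the chosen plan in closing both rings in one operation.
- Against it here: the carbonyls must be put in by two late benzylic oxidations. At that stage C2–H and C2''–H (benzylic and α to oxygen) and five OCH2Ph groups compete with C4–H and C4''–H, and nothing in the substrate favours the wanted positions. Secondary benzylic alkoxides on palladium may also undergo β-hydride elimination, and oxidative addition into electron-rich bromoarenes is slow.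
- Comparison: the alternative trades the labile oxa-Michael stereochemistry for a late selectivity problem that has no handle. It also runs a redox detour, whereas the chosen plan stays at the ketone oxidation level throughout, and it would be longer.

Key step: step 10

Remarks on the chemistry:
- Sense of induction: the thiourea is taken as whichever pseudo-enantiomer, quinidine- or quinine-derived, delivers the arrangement that becomes 2S and 2''S. The conditions are the same for either.
- Descriptors: in the bis-enol drawing of 14 the enol carbon C3 outranks the aryl group, so the formal descriptors there are 2R,2''R. The spatial arrangement is the one that reads 2S,2''S in the keto tautomer and in 15, 16 and 17; an S,S label on the enol drawing would be a mislabel, not a different compound.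
- Numbering: half-reacted species of the twofold steps (mono-benzylated, mono-cyclised, partly debenzylated) are stages of one reaction and are not numbered.

## Route

Step 1
Reactants: 1 2',4',6'-trihydroxyacetophenone
Product: 2 1-[2,4-bis(benzyloxy)-6-hydroxyphenyl]ethanone
Conditions: BnBr (2.05 equiv), K2CO3 (2.2 equiv), DMF, rt
Reagents that add atoms: benzyl bromide, BrCc1ccccc1
Why: Williamson ether synthesis; the hydroxyl hydrogen-bonded to the acetyl carbonyl is the least nucleophilic and should stay free, which gives the free ortho-phenol and the blocked ortho oxygen that both ring A units need.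

Step 2
Reactants: 2 1-[2,4-bis(benzyloxy)-6-hydroxyphenyl]ethanone
Product: 4 1-[2,4-bis(benzyloxy)-3,6-dihydroxyphenyl]ethanone, via potassium aryl sulfate 3 (not isolated)
Conditions: K2S2O8 (1.1 equiv), 10% aq NaOH, pyridine, 0 °C → rt; then aq HCl, Na2SO3, 80 °C
Reagents that add atoms: potassium peroxodisulfate, [K+].[K+].[O-]S(=O)(=O)OOS(=O)(=O)[O-]
Why: Elbs persulfate oxidation; the phenoxide of 2 attacks the peroxide oxygen through the carbon para to O−, the only para position, which lies between the two benzyloxy groups, and acid then cleaves the S–O bond of sulfate 3. The reaction type is established for 2-hydroxy-4,6-dialkoxyacetophenones, and unreacted 2 can be recovered from the organic extract before hydrolysis.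

Step 3
Reactants: 4 1-[2,4-bis(benzyloxy)-3,6-dihydroxyphenyl]ethanone; 5 4-fluorobenzaldehyde
Product: 6 4-[3-acetyl-2,6-bis(benzyloxy)-4-hydroxyphenoxy]benzaldehyde
Conditions: 5 (1.05 equiv), K2CO3 (1.2 equiv), DMF, 90 °C, Ar
Reagents that add atoms: none
Why: Nucleophilic aromatic substitution (addition–elimination) on the para-formyl-activated fluoroarene; the phenoxide flanked by the benzyloxy groups is not conjugated with the acetyl group and is the more nucleophilic, while the other is held in a chelate with the ketone. K2CO3 in an aprotic solvent should not enolise the methyl ketone appreciably, and air is excluded because 4 is a hydroquinone.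

Step 4
Reactants: 6 4-[3-acetyl-2,6-bis(benzyloxy)-4-hydroxyphenoxy]benzaldehyde
Product: 7 1-{2,4-bis(benzyloxy)-3-[4-(1,3-dioxolan-2-yl)phenoxy]-6-hydroxyphenyl}ethanone
Conditions: HOCH2CH2OH (5 equiv), pyridinium p-toluenesulfonate (cat.), toluene, reflux, Dean–Stark
Reagents that add atoms: ethylene glycol, OCCO
Why: Acid-catalysed acetalisation with azeotropic removal of water; the aryl aldehyde reacts, whereas the di-ortho-substituted, hydrogen-bonded aryl methyl ketone should not.

Step 5
Reactants: 7 1-{2,4-bis(benzyloxy)-3-[4-(1,3-dioxolan-2-yl)phenoxy]-6-hydroxyphenyl}ethanone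
Product: 8 tert-butyl 3-{2,4-bis(benzyloxy)-3-[4-(1,3-dioxolan-2-yl)phenoxy]-6-hydroxyphenyl}-3-oxopropanoate
Conditions: LiN(SiMe3)2 (3.2 equiv), THF, −78 °C; Boc2O (1.1 equiv), −78 → 0 °C; aq NH4Cl
Reagents that add atoms: di-tert-butyl dicarbonate, CC(C)(C)OC(=O)OC(=O)OC(C)(C)C
Why: C-tert-butoxycarbonylation of the phenoxide/enolate dianion (the third equivalent of base takes up the acidic product), the same type as C-acylation of polyanions of 2-hydroxyacetophenones. Any aryl carbonate formed at the phenoxide should be funnelled to the same product by Baker–Venkataraman-type O-to-C transfer, and the dioxolane keeps the aldehyde away from the enolate.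

Step 6
Reactants: 2 1-[2,4-bis(benzyloxy)-6-hydroxyphenyl]ethanone
Product: 9 tert-butyl 3-[2,4-bis(benzyloxy)-6-hydroxyphenyl]-3-oxopropanoate
Conditions: LiN(SiMe3)2 (3.2 equiv), THF, −78 °C; Boc2O (1.1 equiv), −78 → 0 °C; aq NH4Cl
Reagents that add atoms: di-tert-butyl dicarbonate, CC(C)(C)OC(=O)OC(=O)OC(C)(C)C
Why: Same C-carboxylation of a phenoxide/enolate dianion as in step 5, on the simpler acetophenone; cold quench avoids lactonisation of the product to a 4-hydroxycoumarin.

Step 7
Reactants: 8 tert-butyl 3-{2,4-bis(benzyloxy)-3-[4-(1,3-dioxolan-2-yl)phenoxy]-6-hydroxyphenyl}-3-oxopropanoate; 10 4-(benzyloxy)benzaldehyde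
Product: 11 tert-butyl 2-{2,4-bis(benzyloxy)-3-[4-(1,3-dioxolan-2-yl)phenoxy]-6-hydroxybenzoyl}-3-[4-(benzyloxy)phenyl]prop-2-enoate (alkene isomers)
Conditions: 10 (1.1 equiv), piperidine (0.2 equiv), AcOH (0.2 equiv), 4 Å MS, toluene, rt
Reagents that add atoms: none
Why: Knoevenagel condensation through the iminium ion of the non-enolisable aldehyde, with the sieves taking up the water. Room temperature and the acetate buffer should keep the ketone-bonded phenol from closing early, and the alkene isomer mixture is used as such.

Step 8
Reactants: 11 tert-butyl 2-{2,4-bis(benzyloxy)-3-[4-(1,3-dioxolan-2-yl)phenoxy]-6-hydroxybenzoyl}-3-[4-(benzyloxy)phenyl]prop-2-enoate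
Product: 12 tert-butyl 2-[2,4-bis(benzyloxy)-3-(4-formylphenoxy)-6-hydroxybenzoyl]-3-[4-(benzyloxy)phenyl]prop-2-enoate
Conditions: pyridinium p-toluenesulfonate (0.2 equiv), acetone/H2O 9:1, 40 °C
Reagents that add atoms: water, O
Why: Acid-catalysed acetal hydrolysis; the oxocarbenium ion is stabilised by the para-aryloxy group, so a weak acid should suffice and the tert-butyl ester and the enone should survive.

Step 9
Reactants: 12 tert-butyl 2-[2,4-bis(benzyloxy)-3-(4-formylphenoxy)-6-hydroxybenzoyl]-3-[4-(benzyloxy)phenyl]prop-2-enoate; 9 tert-butyl 3-[2,4-bis(benzyloxy)-6-hydroxyphenyl]-3-oxopropanoate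
Product: 13 tert-butyl 2-[2,4-bis(benzyloxy)-6-hydroxybenzoyl]-3-[4-(2,6-bis(benzyloxy)-3-{3-[4-(benzyloxy)phenyl]-2-(tert-butoxycarbonyl)prop-2-enoyl}-4-hydroxyphenoxy)phenyl]prop-2-enoate (alkene isomers)
Conditions: 9 (1.05 equiv), piperidine (0.1 equiv), AcOH (0.1 equiv), 4 Å MS, toluene, rt
Reagents that add atoms: none
Why: Second Knoevenagel condensation, now between the active methylene of 9 and the aryl aldehyde of 12. Low amine loading, room temperature and short contact are meant to limit amine-promoted closure or exchange at the alkylidene unit already present.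

Step 10
Reactants: 13 the bis(alkylidene tert-butyl β-keto ester) of the diaryl ether
Product: 14 tert-butyl 5,7-bis(benzyloxy)-2-[4-({5,7-bis(benzyloxy)-2-[4-(benzyloxy)phenyl]-3-(tert-butoxycarbonyl)-4-hydroxy-2H-chromen-6-yl}oxy)phenyl]-4-hydroxy-2H-chromene-3-carboxylate (drawn as the bis-enol; C2 and C2'' arranged as in the 2S,2''S flavanone)
Conditions: N-[3,5-bis(trifluoromethyl)phenyl]thiourea of 9-amino-9-deoxy-epi-quinidine or 9-amino-9-deoxy-epi-quinine (20 mol %, pseudo-enantiomer chosen for the configuration of 14), toluene, −25 °C; cold aq citric acid wash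
Reagents that add atoms: none
Why: At each arm the thiourea should hold the β-keto ester through two hydrogen bonds while the quinuclidine nitrogen takes the proton of the neighbouring ortho-phenol, and the phenoxide adds to the β-carbon of the alkylidene unit, followed by protonation to the enol or keto ester. The closest known reaction type is the cinchona-thiourea-catalysed intramolecular oxa-Michael addition of 2-hydroxyaryl alkylidene β-keto esters to 3-carboxyflavanones, run here at two independent sites of one molecule. Both pyranone rings close in the 6-endo-trig mode, forming O1–C2 and O1''–C2''. C2 and C2'' are each set by the catalyst, which shields one face of the bound enone; the sites are far apart, so no matched or mismatched interplay is expected and the same sense should result at both. The ester raises the electrophilicity and supplies the two-point binding site, so the catalysed path should outrun background closure at −25 °C, and both alkene isomers are expected to converge because addition is reversible at the bound stage. The step needs face selectivity at two sites and the right closing oxygen; the benzyl groups on O5 and O5'' secure the latter, and in unit 2 the only free phenol is the one next to C8''–H, which fixes the 6-aryloxy pattern. Because the two sites react independently, the minor sense at either site should end up mainly in diastereomers of 14 and not in its enantiomer. The acidic wash removes the basic catalyst before the warm step that follows.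

Step 11
Reactants: 14 the bis(3-tert-butoxycarbonyl) biflavanone, penta-O-benzyl
Product: 16 (2S)-5,7-bis(benzyloxy)-6-{4-[(2S)-5,7-bis(benzyloxy)-4-oxochroman-2-yl]phenoxy}-2-[4-(benzyloxy)phenyl]chroman-4-one, via bis(β-keto acid) 15 (not isolated)
Conditions: TsOH·H2O (3 equiv), toluene, 80 °C
Reagents that add atoms: none
Why: Acid removes 2-methylpropene from both tert-butyl esters to give bis(β-keto acid) 15, which decarboxylates thermally through the cyclic six-membered transition state. Acid, not base, is used so that no retro-oxa-Michael opening occurs and C2 and C2'' stay as set; a benzyl ether lost here would be of no consequence, since all five go in step 12.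

Step 12
Reactants: 16 the penta-O-benzyl (2S,2''S)-biflavanone
Product: 17 (2S)-5,7-dihydroxy-6-{4-[(2S)-5,7-dihydroxy-4-oxochroman-2-yl]phenoxy}-2-(4-hydroxyphenyl)chroman-4-one (CNP0184214.1)
Conditions: H2 (1 atm), 10% Pd/C, THF/MeOH 1:1, rt
Reagents that add atoms: none
Why: Hydrogenolysis of the five aryl benzyl ethers; at 1 atm and with the reaction stopped at full conversion, the more slowly reacting benzylic C2–O bonds and the ketones should remain, and the neutral medium does not epimerise C2 or C2''.

## Compound list

1 | 2',4',6'-trihydroxyacetophenone | CC(=O)c1c(O)cc(O)cc1O | starting material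
2 | 1-[2,4-bis(benzyloxy)-6-hydroxyphenyl]ethanone | CC(=O)c1c(O)cc(OCc2ccccc2)cc1OCc1ccccc1 | intermediate
3 | potassium 3-acetyl-2,6-bis(benzyloxy)-4-hydroxyphenyl sulfate | CC(=O)c1c(O)cc(OCc2ccccc2)c(OS(=O)(=O)[O-])c1OCc1ccccc1.[K+] | intermediate (not isolated)
4 | 1-[2,4-bis(benzyloxy)-3,6-dihydroxyphenyl]ethanone | CC(=O)c1c(O)cc(OCc2ccccc2)c(O)c1OCc1ccccc1 | intermediate
5 | 4-fluorobenzaldehyde | O=Cc1ccc(F)cc1 | starting material
6 | 4-[3-acetyl-2,6-bis(benzyloxy)-4-hydroxyphenoxy]benzaldehyde | CC(=O)c1c(O)cc(OCc2ccccc2)c(Oc2ccc(C=O)cc2)c1OCc1ccccc1 | intermediate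
7 | 1-{2,4-bis(benzyloxy)-3-[4-(1,3-dioxolan-2-yl)phenoxy]-6-hydroxyphenyl}ethanone | CC(=O)c1c(O)cc(OCc2ccccc2)c(Oc2ccc(C3OCCO3)cc2)c1OCc1ccccc1 | intermediate
8 | tert-butyl 3-{2,4-bis(benzyloxy)-3-[4-(1,3-dioxolan-2-yl)phenoxy]-6-hydroxyphenyl}-3-oxopropanoate | CC(C)(C)OC(=O)CC(=O)c1c(O)cc(OCc2ccccc2)c(Oc2ccc(C3OCCO3)cc2)c1OCc1ccccc1 | intermediate
9 | tert-butyl 3-[2,4-bis(benzyloxy)-6-hydroxyphenyl]-3-oxopropanoate | CC(C)(C)OC(=O)CC(=O)c1c(O)cc(OCc2ccccc2)cc1OCc1ccccc1 | intermediate
10 | 4-(benzyloxy)benzaldehyde | O=Cc1ccc(OCc2ccccc2)cc1 | starting material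
11 | tert-butyl 2-{2,4-bis(benzyloxy)-3-[4-(1,3-dioxolan-2-yl)phenoxy]-6-hydroxybenzoyl}-3-[4-(benzyloxy)phenyl]prop-2-enoate | CC(C)(C)OC(=O)C(=Cc1ccc(OCc2ccccc2)cc1)C(=O)c1c(O)cc(OCc2ccccc2)c(Oc2ccc(C3OCCO3)cc2)c1OCc1ccccc1 | intermediate
12 | tert-butyl 2-[2,4-bis(benzyloxy)-3-(4-formylphenoxy)-6-hydroxybenzoyl]-3-[4-(benzyloxy)phenyl]prop-2-enoate | CC(C)(C)OC(=O)C(=Cc1ccc(OCc2ccccc2)cc1)C(=O)c1c(O)cc(OCc2ccccc2)c(Oc2ccc(C=O)cc2)c1OCc1ccccc1 | intermediate
13 | tert-butyl 2-[2,4-bis(benzyloxy)-6-hydroxybenzoyl]-3-[4-(2,6-bis(benzyloxy)-3-{3-[4-(benzyloxy)phenyl]-2-(tert-butoxycarbonyl)prop-2-enoyl}-4-hydroxyphenoxy)phenyl]prop-2-enoate | CC(C)(C)OC(=O)C(=Cc1ccc(Oc2c(OCc3ccccc3)cc(O)c(C(=O)C(=Cc3ccc(OCc4ccccc4)cc3)C(=O)OC(C)(C)C)c2OCc2ccccc2)cc1)C(=O)c1c(O)cc(OCc2ccccc2)cc1OCc1ccccc1 | intermediate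
14 | tert-butyl 5,7-bis(benzyloxy)-2-[4-({5,7-bis(benzyloxy)-2-[4-(benzyloxy)phenyl]-3-(tert-butoxycarbonyl)-4-hydroxy-2H-chromen-6-yl}oxy)phenyl]-4-hydroxy-2H-chromene-3-carboxylate (bis-enol drawing; formal descriptors 2R,2''R, same arrangement as 2S,2''S in the keto form) | OC1=C(C(=O)OC(C)(C)C)[C@@H](c2ccc(Oc3c(OCc5ccccc5)cc4c(c3OCc3ccccc3)C(O)=C(C(=O)OC(C)(C)C)[C@@H](c3ccc(OCc5ccccc5)cc3)O4)cc2)Oc2cc(OCc3ccccc3)cc(OCc3ccccc3)c21 | intermediate
15 | (2S)-5,7-bis(benzyloxy)-2-[4-({(2S)-5,7-bis(benzyloxy)-2-[4-(benzyloxy)phenyl]-3-carboxy-4-oxochroman-6-yl}oxy)phenyl]-4-oxochromane-3-carboxylic acid (C3 and C3'' undefined) | O=C1C(C(=O)O)[C@@H](c2ccc(Oc3c(OCc5ccccc5)cc4c(c3OCc3ccccc3)C(=O)C(C(=O)O)[C@@H](c3ccc(OCc5ccccc5)cc3)O4)cc2)Oc2cc(OCc3ccccc3)cc(OCc3ccccc3)c21 | intermediate (not isolated)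
16 | (2S)-5,7-bis(benzyloxy)-6-{4-[(2S)-5,7-bis(benzyloxy)-4-oxochroman-2-yl]phenoxy}-2-[4-(benzyloxy)phenyl]chroman-4-one | O=C1C[C@@H](c2ccc(Oc3c(OCc5ccccc5)cc4c(c3OCc3ccccc3)C(=O)C[C@@H](c3ccc(OCc5ccccc5)cc3)O4)cc2)Oc2cc(OCc3ccccc3)cc(OCc3ccccc3)c21 | intermediate
17 | (2S)-5,7-dihydroxy-6-{4-[(2S)-5,7-dihydroxy-4-oxochroman-2-yl]phenoxy}-2-(4-hydroxyphenyl)chroman-4-one | O=C1C[C@@H](c2ccc(Oc3c(O)cc4c(c3O)C(=O)C[C@@H](c3ccc(O)cc3)O4)cc2)Oc2cc(O)cc(O)c21 | target

## Step count and least certain steps

Total: 12 steps. Longest linear sequence: 11 steps (1, 2, 3, 4, 5, 7, 8, 9, 10, 11, 12); step 6 is the side branch from 2.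

Step 10 (key step). The most likely failure is incomplete face selectivity at one of the two sites. The aroyl groups are di-ortho-substituted and twisted, which may weaken catalyst binding, and some racemic closure may already occur under the amine conditions of steps 7 to 9. Because the centres are remote, the resulting diastereomers would be hard to remove.
- Fallback: two closures in sequence with enrichment in between, setting out from 11.
- Compound 11 is closed under the same thiourea (10 mol %, toluene, −25 °C) to tert-butyl 5,7-bis(benzyloxy)-2-[4-(benzyloxy)phenyl]-6-[4-(1,3-dioxolan-2-yl)phenoxy]-4-hydroxy-2H-chromene-3-carboxylate F1.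
- TsOH·H2O in toluene at 80 °C, followed by aqueous acetone, removes the ester, carbon dioxide and the dioxolane and gives 4-({(2S)-5,7-bis(benzyloxy)-2-[4-(benzyloxy)phenyl]-4-oxochroman-6-yl}oxy)benzaldehyde F2, whose enantiomeric purity could be raised by recrystallisation.
- Knoevenagel condensation of F2 with 9 (piperidine, AcOH, 4 Å MS, toluene, rt) gives tert-butyl 2-[2,4-bis(benzyloxy)-6-hydroxybenzoyl]-3-[4-({(2S)-5,7-bis(benzyloxy)-2-[4-(benzyloxy)phenyl]-4-oxochroman-6-yl}oxy)phenyl]prop-2-enoate F3. In this order no alkylidene unit meets the amine a second time.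
- A second catalysed closure gives tert-butyl 5,7-bis(benzyloxy)-2-[4-({(2S)-5,7-bis(benzyloxy)-2-[4-(benzyloxy)phenyl]-4-oxochroman-6-yl}oxy)phenyl]-4-hydroxy-2H-chromene-3-carboxylate F4, and warm TsOH·H2O brings the detour back to the route at 16.

Step 2. The most likely failure is low conversion through poor solubility of the phenoxide in the aqueous phase, or further oxidation of the electron-rich ring.
- Fallback: oxidation to the quinone and reduction, setting out from 2.
- ON(SO3K)2 (potassium nitrosodisulfonate) with KH2PO4 in acetone/H2O (Teuber oxidation at the free para position) should give 2-acetyl-3,5-bis(benzyloxy)cyclohexa-2,5-diene-1,4-dione F5.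
- Na2S2O4 in EtOAc/H2O reduces F5 to the hydroquinone, which rejoins the route at 4.

Step 3. The most likely failures are arylation at the chelated phenol or at both phenols, and base-promoted aldol condensation between the methyl ketone and an aldehyde.
- Fallback: an Ullmann-type coupling in which the aldehyde is masked from the start, setting out from 4.
- Compound 4 is coupled with commercial 2-(4-bromophenyl)-1,3-dioxolane (CuI, N,N-dimethylglycine, Cs2CO3, dioxane, 90 °C, Ar).
- This gives 7 directly, so the detour rejoins the route at 7 and step 4 is not needed.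

Steps 5 and 6. The most likely failures are acylation at oxygen instead of carbon, double acylation, or lactonisation of the product on warming.
- Fallback: acyl transfer within the molecule, setting out from 7 and from 2.
- Compound 7 is converted with Boc2O and 4-(dimethylamino)pyridine (cat.) in CH2Cl2 into 2-acetyl-3,5-bis(benzyloxy)-4-[4-(1,3-dioxolan-2-yl)phenoxy]phenyl tert-butyl carbonate F6. LiN(SiMe3)2 (2.2 equiv) in THF at −78 → 0 °C should then move the tert-butoxycarbonyl group from oxygen to the enolate carbon (Baker–Venkataraman-type rearrangement), rejoining the route at 8.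
- In the same way 2 gives 2-acetyl-3,5-bis(benzyloxy)phenyl tert-butyl carbonate F7, which rearranges and rejoins the route at 9.

Step 12. The most likely failures are over-reduction (hydrogenolysis of the benzylic C2–O bonds or reduction of the ketones) and incomplete cleavage of the hindered ethers on ring A of unit 2.
- Fallback: a non-reductive Lewis-acid debenzylation, setting out from 16.
- BCl3 with pentamethylbenzene as cation scavenger in CH2Cl2 at −78 °C should cleave all five ethers and give 17 directly.

## Further compounds

F1 | step 10 | tert-butyl 5,7-bis(benzyloxy)-2-[4-(benzyloxy)phenyl]-6-[4-(1,3-dioxolan-2-yl)phenoxy]-4-hydroxy-2H-chromene-3-carboxylate (enol drawing; C2 arranged as in the 2S flavanone) | OC1=C(C(=O)OC(C)(C)C)[C@@H](c2ccc(OCc3ccccc3)cc2)Oc2cc(OCc3ccccc3)c(Oc3ccc(C4OCCO4)cc3)c(OCc3ccccc3)c21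
F2 | step 10 | 4-({(2S)-5,7-bis(benzyloxy)-2-[4-(benzyloxy)phenyl]-4-oxochroman-6-yl}oxy)benzaldehyde | O=Cc1ccc(Oc2c(OCc3ccccc3)cc3c(c2OCc2ccccc2)C(=O)C[C@@H](c2ccc(OCc4ccccc4)cc2)O3)cc1
F3 | step 10 | tert-butyl 2-[2,4-bis(benzyloxy)-6-hydroxybenzoyl]-3-[4-({(2S)-5,7-bis(benzyloxy)-2-[4-(benzyloxy)phenyl]-4-oxochroman-6-yl}oxy)phenyl]prop-2-enoate | CC(C)(C)OC(=O)C(=Cc1ccc(Oc2c(OCc3ccccc3)cc3c(c2OCc2ccccc2)C(=O)C[C@@H](c2ccc(OCc4ccccc4)cc2)O3)cc1)C(=O)c1c(O)cc(OCc2ccccc2)cc1OCc1ccccc1
F4 | step 10 | tert-butyl 5,7-bis(benzyloxy)-2-[4-({(2S)-5,7-bis(benzyloxy)-2-[4-(benzyloxy)phenyl]-4-oxochroman-6-yl}oxy)phenyl]-4-hydroxy-2H-chromene-3-carboxylate (enol drawing; C2 arranged as in the 2S flavanone) | OC1=C(C(=O)OC(C)(C)C)[C@@H](c2ccc(Oc3c(OCc5ccccc5)cc4c(c3OCc3ccccc3)C(=O)C[C@@H](c3ccc(OCc5ccccc5)cc3)O4)cc2)Oc2cc(OCc3ccccc3)cc(OCc3ccccc3)c21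
F5 | step 2 | 2-acetyl-3,5-bis(benzyloxy)cyclohexa-2,5-diene-1,4-dione | CC(=O)C1=C(OCc2ccccc2)C(=O)C(OCc2ccccc2)=CC1=O
F0 | step 3 | none | none
F6 | step 5 | 2-acetyl-3,5-bis(benzyloxy)-4-[4-(1,3-dioxolan-2-yl)phenoxy]phenyl tert-butyl carbonate | CC(=O)c1c(OC(=O)OC(C)(C)C)cc(OCc2ccccc2)c(Oc2ccc(C3OCCO3)cc2)c1OCc1ccccc1
F7 | step 6 | 2-acetyl-3,5-bis(benzyloxy)phenyl tert-butyl carbonate | CC(=O)c1c(OC(=O)OC(C)(C)C)cc(OCc2ccccc2)cc1OCc1ccccc1
F0 | step 12 | none | none
A1 | alternative 1 | methyl 4-{(2S)-2-[4-(benzyloxy)phenyl]-4-oxo-3,4-dihydro-2H-pyran-6-yl}-2-(4-bromophenoxy)-3-oxobutanoate | COC(=O)C(Oc1ccc(Br)cc1)C(=O)CC1=CC(=O)C[C@@H](c2ccc(OCc3ccccc3)cc2)O1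
A2 | alternative 1 | (2S)-2-[4-(benzyloxy)phenyl]-6-(4-bromophenoxy)-5,7-dihydroxychroman-4-one | O=C1C[C@@H](c2ccc(OCc3ccccc3)cc2)Oc2cc(O)c(Oc3ccc(Br)cc3)c(O)c21
A3 | alternative 2 | 1,3-bis(benzyloxy)-2-(ethynyloxy)-5-(methoxymethoxy)benzene | C#COc1c(OCc2ccccc2)cc(OCOC)cc1OCc1ccccc1
A4 | alternative 2 | methyl coumalate (methyl 2-oxo-2H-pyran-5-carboxylate) | COC(=O)C1=COC(=O)C=C1
A5 | alternative 2 | methyl 4-[2,6-bis(benzyloxy)-4-(methoxymethoxy)phenoxy]benzoate | COC(=O)c1ccc(Oc2c(OCc3ccccc3)cc(OCOC)cc2OCc2ccccc2)cc1
A6 | alternative 3 | (1S)-1-[4-(2,6-bis(benzyloxy)-4-bromo-3-{(3S)-3-[4-(benzyloxy)phenyl]-3-hydroxypropyl}phenoxy)phenyl]-3-[2,4-bis(benzyloxy)-6-bromophenyl]propan-1-ol | O[C@@H](CCc1c(Br)cc(OCc2ccccc2)cc1OCc1ccccc1)c1ccc(Oc2c(OCc3ccccc3)cc(Br)c(CC[C@H](O)c3ccc(OCc4ccccc4)cc3)c2OCc2ccccc2)cc1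
A7 | alternative 3 | (2S)-5,7-bis(benzyloxy)-6-{4-[(2S)-5,7-bis(benzyloxy)chroman-2-yl]phenoxy}-2-[4-(benzyloxy)phenyl]chromane | C1C[C@@H](c2ccc(Oc3c(OCc5ccccc5)cc4c(c3OCc3ccccc3)CC[C@@H](c3ccc(OCc5ccccc5)cc3)O4)cc2)Oc2cc(OCc3ccccc3)cc(OCc3ccccc3)c21
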